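**Plan**

1. Numbering: chain C1–C6 (C2 ketone, C3 carbinol, C5–C6 epoxide); ring A C1'–C6' (C1' on C3, C4' = C(CH3)Cl, C5' = CHBr). The C3 oxygen lies 1,4 across ring A from C4', so a temporary C3–O–C4' ether bridge turns ring A plus C3 into a 2-oxabicyclo[2.2.2]oct-5-ene, the adduct of a ketone C=O and a cyclohexa-1,3-diene.
2. Cuts, last to first: epoxide oxygen; the C5=C6 isopropylidene unit (cross-metathesis; allyl stands in for prenyl so that bromine meets only one reactive alkene); C5'–Br and C4'–Cl; C1–C2; C6'–H with C4'–O restored; then C3–C1' and O–C4' together, leaving 1-methylcyclohexa-1,3-diene and ethyl 2-oxopent-4-enoate.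
3. Forward: ring A is present in the diene; the dihydropyran ring closes in the cycloaddition and is reopened by ionic hydrogenation; the ester becomes the methyl ketone, ring A is halogenated, and cross-metathesis and epoxidation finish C4–C6.
4. Stereochemistry: C3 and C1' come from the (S,S)-t-Bu-bis(oxazoline) copper catalyst and the endo transition state. C4' and C5' are relayed from C1' through trans-diaxial steps and a final 1,2-interchange of the halogens, because the target's halogens are trans-diequatorial and a direct Br–Cl addition would give the diaxial isomer. C5 comes from the D-fructose-derived Shi ketone.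

Key step: step 5

Remark: "syn" and "anti" name the ring-A face relative to the C1' side chain; the (S,S)-ligand is assumed to expose the si face of the chelated ketone, as the square-planar chelate model predicts.

**Route**

Step 1
Reactants: 1 3-methylcyclohex-2-en-1-one
Product: 2 N'-(3-methylcyclohex-2-en-1-ylidene)-4-methylbenzenesulfonohydrazide
Conditions: TsNHNH2, MeOH, cat. HCl, rt
Reagents that add atoms: 4-methylbenzenesulfonohydrazide, Cc1ccc(cc1)S(=O)(=O)NN
Why: Acid-catalysed hydrazone formation from a ketone and a sulfonyl hydrazide is routine for enones, and the E/Z mixture is used as such since no lasting stereocentre is made.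

Step 2
Reactants: 2 N'-(3-methylcyclohex-2-en-1-ylidene)-4-methylbenzenesulfonohydrazide
Product: 4 1-methylcyclohexa-1,3-diene, via 5-methylcyclohexa-1,5-dienyllithium 3 (not isolated)
Conditions: MeLi (2.2 equiv), Et2O, 0 °C to rt; then H2O
Reagents that add atoms: methyllithium, [Li]C (lithium of 3 only; nothing stays in 4)
Why: Shapiro reaction, in which MeLi removes N–H and the α'-proton, the dianion loses sulfinate and N2 to give vinyllithium 3, and protonation leaves the new alkene conjugated with the untouched methyl-bearing one, with no stereocentre formed.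

Step 3
Reactants: 5 ethyl 1,3-dithiane-2-carboxylate; 6 3-bromoprop-1-ene
Product: 7 ethyl 2-(prop-2-en-1-yl)-1,3-dithiane-2-carboxylate
Conditions: NaH, DMF, 0 °C to rt
Reagents that add atoms: none
Why: SN2 alkylation of the sodium salt of the ester-stabilised dithiane carbanion (an acyl-anion equivalent) with an allylic bromide is standard and forms no stereocentre.

Step 4
Reactants: 7 ethyl 2-(prop-2-en-1-yl)-1,3-dithiane-2-carboxylate
Product: 8 ethyl 2-oxopent-4-enoate
Conditions: PhI(OCOCF3)2, MeCN–H2O (9:1), 0 °C
Reagents that add atoms: water, O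
Why: Oxidative dethioacetalisation, in which the hypervalent iodine reagent activates sulfur and water captures the thionium ion to release the 1,2-dicarbonyl, while the monosubstituted alkene is far less nucleophilic than sulfur and is left alone.

Step 5
Reactants: 4 1-methylcyclohexa-1,3-diene; 8 ethyl 2-oxopent-4-enoate
Product: 9 ethyl (1R,3S,4S)-1-methyl-3-(prop-2-en-1-yl)-2-oxabicyclo[2.2.2]oct-5-ene-3-carboxylate (ester endo)
Conditions: Cu(OTf)2 (10 mol %), 2,2'-(propane-2,2-diyl)bis[(4S)-4-tert-butyl-4,5-dihydro-1,3-oxazole] (11 mol %), CH2Cl2, 0 °C to rt, 4 in excess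
Reagents that add atoms: none
Why: The keto ester binds divalent copper through both carbonyl oxygens in the square-planar Cu(OTf)2–bis(oxazoline) complex, and its ketone C=O then adds across the termini of the s-cis-locked diene in an asynchronous hetero-Diels–Alder reaction, the closest known case being the same catalyst with ethyl pyruvate or glyoxylates and cyclohexa-1,3-diene. The one new ring, the six-membered dihydropyran ring of the oxabicycle, closes by this [4+2] cycloaddition, C3–C1' forming ahead of O–C4'. C3 is set by the ligand, whose tert-butyl group covers the re face of the chelated ketone so that the diene meets the si face; C1' is set by the endo transition state, in which the copper-bound ester lies under the diene and ends syn to the new alkene; C4' follows because both bonds form on one face of the cyclic diene. The methyl group fixes the regiochemistry, since it enlarges the HOMO coefficient at the remote terminus (bond to carbon) and stabilises positive charge at C4' (bond to oxygen). The step therefore needs regio-, endo- and facial selectivity and must outrun the carbonyl-ene reaction and migration of the alkene of 8 into conjugation, which the chelate geometry, the locked diene and the mild conditions are expected to secure.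

Step 6
Reactants: 9 ethyl (1R,3S,4S)-1-methyl-3-(prop-2-en-1-yl)-2-oxabicyclo[2.2.2]oct-5-ene-3-carboxylate
Product: 10 ethyl (2S)-2-hydroxy-2-[(1S)-4-methylcyclohex-3-en-1-yl]pent-4-enoate
Conditions: Et3SiH (5 equiv), BF3·OEt2 (2.5 equiv), CH2Cl2, −78 to −20 °C; aq. NaHCO3
Reagents that add atoms: none
Why: Ionic hydrogenation of an allylic ether, in which BF3 ionises the tertiary allylic C4'–O bond (C3–O cannot ionise next to the ester) and Et3SiH gives hydride to the less hindered terminus C6' of the allyl cation, which should leave the trisubstituted C4'=C5' alkene and the free C3 hydroxyl without touching C3 or C1'.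

Step 7
Reactants: 10 ethyl (2S)-2-hydroxy-2-[(1S)-4-methylcyclohex-3-en-1-yl]pent-4-enoate
Product: 11 (2S)-2-hydroxy-N-methoxy-N-methyl-2-[(1S)-4-methylcyclohex-3-en-1-yl]pent-4-enamide
Conditions: AlMe3, MeNHOMe·HCl, CH2Cl2, 0 °C to reflux
Reagents that add atoms: N,O-dimethylhydroxylamine hydrochloride, CNOC.Cl
Why: Weinreb aminolysis of the ester by the aluminium amide made in the flask, helped by chelation of aluminium between the α-alkoxide and the ester carbonyl, with no stereocentre touched.

Step 8
Reactants: 11 (2S)-2-hydroxy-N-methoxy-N-methyl-2-[(1S)-4-methylcyclohex-3-en-1-yl]pent-4-enamide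
Product: 12 (3S)-3-hydroxy-3-[(1S)-4-methylcyclohex-3-en-1-yl]hex-5-en-2-one
Conditions: MeMgBr (3.5 equiv), THF, −20 to 0 °C; aq. NH4Cl
Reagents that add atoms: methylmagnesium bromide, C[Mg]Br
Why: Grignard addition to a Weinreb amide stops at the chelated tetrahedral intermediate, which gives the methyl ketone only on work-up, the tertiary hydroxyl merely consuming one equivalent as its alkoxide.

Step 9
Reactants: 12 (3S)-3-hydroxy-3-[(1S)-4-methylcyclohex-3-en-1-yl]hex-5-en-2-one
Product: 14 (3S)-3-hydroxy-3-[(1S,3S,6R)-6-methyl-7-oxabicyclo[4.1.0]heptan-3-yl]hex-5-en-2-one, via bromohydrin 13 (not isolated)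
Conditions: NBS (1.05 equiv), acetone–H2O, 0 °C; then K2CO3, rt
Reagents that add atoms: water, O; N-bromosuccinimide, O=C1CCC(=O)N1Br (bromine of 13 only)
Why: Bromohydrin formation then Williamson-type closure, in which Br+ adds reversibly and only to the trisubstituted ring alkene, water opens the bromonium ion at the tertiary C4' in the trans-diaxial (Fürst–Plattner) sense and so selects the bromonium ion anti to the equatorial side chain (13: Br axial on C5', OH axial on C4' syn), and the C4' alkoxide then displaces bromide with inversion to give the epoxide syn to the side chain, the course by which limonene gives its trans-oxide.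

Step 10
Reactants: 14 (3S)-3-hydroxy-3-[(1S,3S,6R)-6-methyl-7-oxabicyclo[4.1.0]heptan-3-yl]hex-5-en-2-one
Product: 15 (3S)-3-[(1S,3R,4R)-3-chloro-4-hydroxy-4-methylcyclohexyl]-3-hydroxyhex-5-en-2-one
Conditions: LiCl, AcOH, THF, rt
Reagents that add atoms: lithium chloride, [Li+].[Cl-]
Why: Acid-assisted SN2 opening of the epoxide by chloride at the less substituted C5' with inversion, which is also the trans-diaxial opening of this epoxide, puts chlorine on C5' anti and leaves the tertiary C4' hydroxyl syn.

Step 11
Reactants: 15 (3S)-3-[(1S,3R,4R)-3-chloro-4-hydroxy-4-methylcyclohexyl]-3-hydroxyhex-5-en-2-one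
Product: 16 (3S)-3-[(1S,3R,4R)-4-bromo-3-chloro-4-methylcyclohexyl]-3-hydroxyhex-5-en-2-one
Conditions: HBr (gas), CH2Cl2, −40 to −10 °C
Reagents that add atoms: hydrogen bromide, Br
Why: SN1 substitution of the tertiary alcohol, in which the C4' cation is bridged by (or attacked anti to) the antiperiplanar axial chlorine on C5', so bromide enters on the face that water left (retention) and the trans-diaxial bromochloride results, while the C3 hydroxyl next to the ketone cannot ionise.

Step 12
Reactants: 16 (3S)-3-[(1S,3R,4R)-4-bromo-3-chloro-4-methylcyclohexyl]-3-hydroxyhex-5-en-2-one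
Product: 17 (3S)-3-[(1S,3S,4S)-3-bromo-4-chloro-4-methylcyclohexyl]-3-hydroxyhex-5-en-2-one
Conditions: MeNO2, 60 °C, dark; chromatography, recovered 16 heated again
Reagents that add atoms: none
Why: Thermal 1,2-interchange of vicinal trans-diaxial halogens (dyotropic rearrangement, the diaxial-to-diequatorial change known for 5α-bromo-6β-chloro steroids), in which bromine moves from C4' to C5' on the syn face while chlorine moves from C5' to C4' on the anti face through a bridged ion pair, inverting both centres to the diequatorial arrangement; it is an equilibrium, so 17 is separated and 16 recycled.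

Step 13
Reactants: 17 (3S)-3-[(1S,3S,4S)-3-bromo-4-chloro-4-methylcyclohexyl]-3-hydroxyhex-5-en-2-one
Product: 18 (3S)-3-[(1S,3S,4S)-3-bromo-4-chloro-4-methylcyclohexyl]-3-hydroxy-6-methylhept-5-en-2-one
Conditions: RuCl2(=CHPh)(H2IMes)(PCy3) (second-generation Grubbs catalyst, 5 mol %), 2-methylbut-2-ene/CH2Cl2, 40 °C
Reagents that add atoms: 2-methylbut-2-ene, CC=C(C)C
Why: Olefin cross-metathesis with excess 2-methylbut-2-ene turns the monosubstituted alkene into the prenyl group with loss of propene, and the catalyst tolerates alkyl halides, the ketone and the tertiary alcohol.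

Step 14
Reactants: 18 (3S)-3-[(1S,3S,4S)-3-bromo-4-chloro-4-methylcyclohexyl]-3-hydroxy-6-methylhept-5-en-2-one
Product: 19 (3S)-3-[(1S,3S,4S)-3-bromo-4-chloro-4-methylcyclohexyl]-4-[(2R)-3,3-dimethyloxiran-2-yl]-3-hydroxybutan-2-one
Conditions: D-fructose-derived Shi ketone (30 mol %), Oxone (2KHSO5·KHSO4·K2SO4), K2CO3, Bu4NHSO4, MeCN–CH2(OMe)2 / aq. Na2B4O7 buffer, 0 °C
Reagents that add atoms: potassium peroxymonosulfate, [K+].[O-]S(=O)(=O)OO
Why: Shi asymmetric epoxidation, in which the dioxirane of the chiral ketone transfers oxygen through the spiro transition state that gives the (R)-epoxide at C5 for R–CH=CMe2 alkenes under reagent control, and the buffered basic medium keeps the hydroxy epoxide from cyclising.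

**Compound list**

1 | 3-methylcyclohex-2-en-1-one | CC1=CC(=O)CCC1 | starting material
2 | N'-(3-methylcyclohex-2-en-1-ylidene)-4-methylbenzenesulfonohydrazide (E/Z mixture) | CC1=CC(=NNS(=O)(=O)c2ccc(C)cc2)CCC1 | intermediate
3 | (5-methylcyclohexa-1,5-dien-1-yl)lithium | [Li]C1=CCCC(C)=C1 | intermediate
4 | 1-methylcyclohexa-1,3-diene | CC1=CC=CCC1 | intermediate
5 | ethyl 1,3-dithiane-2-carboxylate | CCOC(=O)C1SCCCS1 | starting material
6 | 3-bromoprop-1-ene | C=CCBr | starting material
7 | ethyl 2-(prop-2-en-1-yl)-1,3-dithiane-2-carboxylate | CCOC(=O)C1(CC=C)SCCCS1 | intermediate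
8 | ethyl 2-oxopent-4-enoate | CCOC(=O)C(=O)CC=C | intermediate
9 | ethyl (1R,3S,4S)-1-methyl-3-(prop-2-en-1-yl)-2-oxabicyclo[2.2.2]oct-5-ene-3-carboxylate | CCOC(=O)[C@](O2)(CC=C)[C@H]1CC[C@]2(C)C=C1 | intermediate
10 | ethyl (2S)-2-hydroxy-2-[(1S)-4-methylcyclohex-3-en-1-yl]pent-4-enoate | CCOC(=O)[C@](O)(CC=C)[C@H]1CCC(C)=CC1 | intermediate
11 | (2S)-2-hydroxy-N-methoxy-N-methyl-2-[(1S)-4-methylcyclohex-3-en-1-yl]pent-4-enamide | CON(C)C(=O)[C@](O)(CC=C)[C@H]1CCC(C)=CC1 | intermediate
12 | (3S)-3-hydroxy-3-[(1S)-4-methylcyclohex-3-en-1-yl]hex-5-en-2-one | CC(=O)[C@](O)(CC=C)[C@H]1CCC(C)=CC1 | intermediate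
13 | (3S)-3-[(1S,3R,4R)-3-bromo-4-hydroxy-4-methylcyclohexyl]-3-hydroxyhex-5-en-2-one | CC(=O)[C@](O)(CC=C)[C@H]1CC[C@@](C)(O)[C@H](Br)C1 | intermediate
14 | (3S)-3-hydroxy-3-[(1S,3S,6R)-6-methyl-7-oxabicyclo[4.1.0]heptan-3-yl]hex-5-en-2-one | CC(=O)[C@](O)(CC=C)[C@H]1CC[C@@]2(C)O[C@H]2C1 | intermediate
15 | (3S)-3-[(1S,3R,4R)-3-chloro-4-hydroxy-4-methylcyclohexyl]-3-hydroxyhex-5-en-2-one | CC(=O)[C@](O)(CC=C)[C@H]1CC[C@@](C)(O)[C@H](Cl)C1 | intermediate
16 | (3S)-3-[(1S,3R,4R)-4-bromo-3-chloro-4-methylcyclohexyl]-3-hydroxyhex-5-en-2-one | CC(=O)[C@](O)(CC=C)[C@H]1CC[C@@](C)(Br)[C@H](Cl)C1 | intermediate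
17 | (3S)-3-[(1S,3S,4S)-3-bromo-4-chloro-4-methylcyclohexyl]-3-hydroxyhex-5-en-2-one | CC(=O)[C@](O)(CC=C)[C@H]1CC[C@](C)(Cl)[C@@H](Br)C1 | intermediate
18 | (3S)-3-[(1S,3S,4S)-3-bromo-4-chloro-4-methylcyclohexyl]-3-hydroxy-6-methylhept-5-en-2-one | CC(=O)[C@](O)(CC=C(C)C)[C@H]1CC[C@](C)(Cl)[C@@H](Br)C1 | intermediate
19 | (3S)-3-[(1S,3S,4S)-3-bromo-4-chloro-4-methylcyclohexyl]-4-[(2R)-3,3-dimethyloxiran-2-yl]-3-hydroxybutan-2-one | CC(=O)[C@](O)(C[C@H]1OC1(C)C)[C@H]1CC[C@](C)(Cl)[C@@H](Br)C1 | target

**Count and risks**

Total steps: 14. Longest linear sequence: 12 (steps 1, 2 and 5–14; the branch through steps 3 and 4 is equally long).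

Steps most likely to fail:

Step 12. The halogen interchange is an equilibrium that lacks the 1,3-diaxial strain which drives it in steroids, so it may rest on the side of 16. Ionisation of the tertiary bromide may also end in loss of HBr or in ether formation by the C3 hydroxyl. The fallback sets out from 12 and adds Br–Cl in one step. Silylation with 1-(trimethylsilyl)imidazole gives the trimethylsilyl ether F1, which keeps the hydroxyl from closing onto the bromonium ion. Bu4NBrCl2 in CH2Cl2 at −78 °C then adds Br–Cl anti across the ring alkene. The adduct that arises from the bromonium ion syn to the side chain with chloride attack at C4' is the silylated bromochloride F2. It is expected to be the minor adduct beside the trans-diaxial one; it is separated by chromatography, and the unwanted adducts are returned to F1 with zinc in acetic acid. K2CO3 in MeOH removes the silyl group and the route is rejoined at 17.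

Step 6. The allyl cation may lose a proton to give dienes, take hydride at C4', or be captured by the ester carbonyl, and acid may re-close the product alkene onto the hydroxyl. The fallback sets out from 9 and separates ionisation from reduction. LiOH gives the carboxylic acid F3. Catalytic CF3CO2H in CH2Cl2 ionises C4'–O, and the carboxyl group captures the cation at C6' to give the cis-fused allylic γ-lactone F4 with the C4'=C5' alkene in place, a known rearrangement of such cycloadduct acids. Pd(PPh3)4 (zerovalent palladium) with NaBH4 cleaves the allylic C6'–O bond, hydride entering at the less hindered terminus, to give the hydroxy acid F5. Coupling with MeNHOMe·HCl (EDC, i-Pr2NEt) rejoins the route at 11.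

Step 5. The ketone may react by the ene pathway instead of closing the hindered tertiary C–O bond, the alkene of 8 may migrate into conjugation, or facial selectivity may erode with the 1-methyl diene. The fallback sets out from 8 and moves stereocontrol to an auxiliary. Transesterification with (1R,2S,5R)-5-methyl-2-(2-phenylpropan-2-yl)cyclohexan-1-ol (cat. Ti(OEt)4, toluene) gives the 8-phenylmenthyl keto ester F6. Cycloaddition with 4 under SnCl4 at −78 °C, with the phenyl ring expected to shield the re face of the chelated ketone, gives the auxiliary-bearing cycloadduct F7. Ring opening as in step 6 gives the 8-phenylmenthyl hydroxy ester F8, and aminolysis as in step 7 releases the auxiliary and rejoins the route at 11.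

Further compounds
F1 | step 12 | (3S)-3-[(1S)-4-methylcyclohex-3-en-1-yl]-3-[(trimethylsilyl)oxy]hex-5-en-2-one | CC(=O)[C@](O[Si](C)(C)C)(CC=C)[C@H]1CCC(C)=CC1
F2 | step 12 | (3S)-3-[(1S,3S,4S)-3-bromo-4-chloro-4-methylcyclohexyl]-3-[(trimethylsilyl)oxy]hex-5-en-2-one | CC(=O)[C@](O[Si](C)(C)C)(CC=C)[C@H]1CC[C@](C)(Cl)[C@@H](Br)C1
F3 | step 6 | (1R,3S,4S)-1-methyl-3-(prop-2-en-1-yl)-2-oxabicyclo[2.2.2]oct-5-ene-3-carboxylic acid | OC(=O)[C@](O2)(CC=C)[C@H]1CC[C@]2(C)C=C1
F4 | step 6 | (3S,3aS,7aR)-3-hydroxy-6-methyl-3-(prop-2-en-1-yl)-3a,4,5,7a-tetrahydro-1-benzofuran-2(3H)-one | O=C1O[C@@H]2C=C(C)CC[C@@H]2[C@@]1(O)CC=C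
F5 | step 6 | (2S)-2-hydroxy-2-[(1S)-4-methylcyclohex-3-en-1-yl]pent-4-enoic acid | OC(=O)[C@](O)(CC=C)[C@H]1CCC(C)=CC1
F6 | step 5 | (1R,2S,5R)-5-methyl-2-(2-phenylpropan-2-yl)cyclohexyl 2-oxopent-4-enoate | C[C@@H]1CC[C@H]([C@@H](C1)OC(=O)C(=O)CC=C)C(C)(C)c1ccccc1
F7 | step 5 | (1R,2S,5R)-5-methyl-2-(2-phenylpropan-2-yl)cyclohexyl (1R,3S,4S)-1-methyl-3-(prop-2-en-1-yl)-2-oxabicyclo[2.2.2]oct-5-ene-3-carboxylate | C[C@@H]1CC[C@H]([C@@H](C1)OC(=O)[C@](O2)(CC=C)[C@H]3CC[C@]2(C)C=C3)C(C)(C)c1ccccc1
F8 | step 5 | (1R,2S,5R)-5-methyl-2-(2-phenylpropan-2-yl)cyclohexyl (2S)-2-hydroxy-2-[(1S)-4-methylcyclohex-3-en-1-yl]pent-4-enoate | C[C@@H]1CC[C@H]([C@@H](C1)OC(=O)[C@](O)(CC=C)[C@H]2CCC(C)=CC2)C(C)(C)c1ccccc1
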